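## The problem

The target is a 2H-chromene: a benzene ring (C4a–C5–C6–C7–C8–C8a) fused to a pyran ring (O1–C2–C3=C4–C4a–C8a). The quaternary C2 carries a methyl group and a CH2O group esterified with ferulic acid. The benzene ring has four different substituents in a 1,2,3,5 pattern (C4a alkenyl, C8a oxygen, C8 methoxy, C6 acetyl) and hydrogen only at C5 and C7, so the ring has to be built or bought without positional isomers.

C2 (R) is the only stereocentre. It is quaternary, oxygen-bearing and allylic, and no other centre can control it. It therefore has to be imported, and its C2–O1 bond must never be broken afterwards, because ionisation or electrocyclic opening of the chromene would racemise it.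

The fragile parts are the styrene-type C3=C4 bond (acid, light), the aryl methyl ketone (enolisation, nucleophiles) and the cinnamate with its free phenol (base, transesterification). The ester oxygen sits on a neopentyl-type carbon, which rules out esterification by substitution at that carbon.

The feature that opens a short construction is that the six ring carbons fall into three two-carbon units: C4a≡C5 on the C4 side chain, C8a≡C8 on O1 (an ynol ether) and C6≡C7 of but-3-yn-2-one. The C8 oxygen can be carried as a silyl group on the ynol ether terminus, which should also steer the regiochemistry.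

Two points need correcting before this can be used. First, an ynol ether whose oxygen sits on an allylic carbon is an allyl alkynyl ether and is expected to undergo [3,3] rearrangement to a ketene far below room temperature. The C3=C4 bond therefore cannot be present in the diyne and is carried as a C4 methyl ether, to be lost as methanol at the end. Second, the two alkyne termini (H at C5, silicon at C8) must be distinguishable when the C5 alkyne is unmasked.

## Retrosynthesis

**Target 25 back to alcohol 20 and acid 22.** The last operations are removal of a phenolic acetate (24 to 25), creation of C3=C4 by loss of methanol from the 4-methoxychroman 23 (23 to 24), and the ester C–O bond (20 + 22 to 23). The acyl C–O bond is cut rather than the alkyl C–O bond, because the CH2 group next to quaternary C2 would resist substitution. The phenol of ferulic acid 21 is masked as its acetate 22 so that it cannot be acylated. The elimination is placed after the esterification, because a free CH2OH group in 20 could trap the C4 cation as a bridged ether. The forward steps must only be mild enough for a cinnamate and an aryl ketone.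

**Alcohol 20 back to the arylsilane 17.** The C8–O bond is cut to a C8–Si bond: oxidation of the arylsilane 17 gives phenol 19, and methylation gives 20. Silicon is preferred over boron or halogen at C8 because it can be carried on an ynol ether and is needed there anyway for regiocontrol. The same fluoride treatment also removes the silyl ether on the primary oxygen.

**Arylsilane 17 back to diyne 15 and butynone 16 (key disconnection).** Three bonds are cut: C4a–C8a, C5–C6 and C7–C8. This opens the benzene ring and the pyran ring together and reduces the bicyclic core to an acyclic diyne with one stereocentre plus a four-carbon ynone. The alternative cuts of the arene (stepwise substitution of a bought benzene) would need four regiochemical decisions; this one needs only the orientation of 16. The forward reaction must join an O-tert-alkyl ynol ether and a terminal alkyne at a metal near room temperature, and must place the acetyl-bearing carbon on C5. The tether is saturated (C3H2, C4H–OMe) so that no sigmatropic path exists, and the quaternary C2 helps the 1,7-diyne to fold.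

**Diyne 15 back to the tertiary alcohol 8.** The ynol ether C–O bond is cut to the alcohol 8 and trichloroethylene 9, by way of dichlorovinyl ether 11 and the silylated ynol ether 14. The C5–H bond is traced to a C5–SiMe3 bond. The silyl group on the ynol ether terminus is chosen as diisopropyl(methoxy)silyl: it is hindered enough to survive the methoxide that removes the trimethylsilyl group, its methoxy group exchanges with methanol without change, and it remains oxidisable. The ynol ether is made as late as possible because it is the most labile function of the route.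

**Alcohol 8 back to aldehyde 4 and trimethylsilylacetylene 5.** The C4–C4a bond is cut to aldehyde 4 and the acetylide of 5 (giving diol 7), and the C4 oxygen is methylated (7 to 8). The aldehyde addition installs the alkyne and the oxygen that masks the alkene in one step. The new C4 centre need not be controlled.

**Aldehyde 4 back to (S)-2-methylglycidol 1.** The aldehyde comes from oxidative cleavage of the alkene 3, and the C3–C(vinyl) bond is cut to the silyl-protected epoxide 2 and a vinyl-metal nucleophile. The epoxide CH2 becomes C3 and the CH2OH arm becomes the ester-bearing carbon, which is why the S enantiomer of the glycidol is required. The triisopropylsilyl ether is chosen because it should not migrate to the tertiary alkoxide formed later.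

## Roads not taken

**Alternative 1:** The CH2–O bond on C2 is cut back to a methyl C–H bond. A temporary (3R) hydroxyl, as its diethylhydrosilyl ether A2, directs an iridium catalyst ([Ir(cod)OMe]2 with a tetramethylphenanthroline ligand) to silylate one of the two geminal methyl groups. This gives the trans-fused oxasilolane A1 and sets C2 by relay. Oxidation of the C–Si bond then gives the hydroxymethyl group, and the C3 oxygen is eliminated to give C3=C4.
- Merits: the arene and pyran come from classical chromene chemistry, the silylation of a γ-methyl C–H bond of an alcohol is an established reaction class, and the C3 oxygen serves twice.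
- Weak points: both methyl groups are gauche to the C3 oxygen, so the configuration at C2 rests on a preference for the trans-fused bicycle that is not secured. The C3 carbinol must first be made enantiopure. After oxidation a secondary and a primary hydroxyl must be differentiated before elimination.
- Comparison: its key step has better precedent than step 9 of the chosen plan. Against that, the chosen plan takes C2 intact from the chiral pool and does not depend on a diastereoselection between two near-equivalent methyl groups.

**Alternative 2:** The O1–C2 and C3=C4 bonds are cut. A secondary-amine catalyst (a diarylprolinol silyl ether with an acid) would join salicylaldehyde A4 and the β,β-disubstituted enal A5 by oxa-Michael addition and aldol condensation, giving the chromene-3-carbaldehyde A3 with C2 set in the same step.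
- Merits: it is the shortest road, the arene is bought complete, and ring and stereocentre arise in one catalytic step.
- Weak points: the known reaction works for enals with one β-substituent. Here the β-carbon bears methyl and silyloxymethyl groups of similar size, the iminium ion is less electrophilic and can isomerise, and the oxa-Michael step is reversible, so both rate and enantioselectivity are doubtful. The formyl group at C3 is not in the target and must be removed by a rhodium-mediated decarbonylation on a sensitive chromene.
- Comparison: in step count this road is better than the chosen plan. The chosen plan sets against it a secure absolute configuration and no superfluous carbon.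

**Alternative 3:** The C8a–O1 bond is cut. The tertiary alkoxide of the β-hydroxy ketone A7, derived from (R)-citramalic acid A8, displaces an aryl fluoride ortho to the ketone and closes the chromanone A6. The ester is later reduced to the CH2OH group, and the C4 ketone is reduced and dehydrated to give the alkene.
- Merits: every step is of a known type, the stereocentre comes from the chiral pool, and the closure does not touch the C2–O bond.
- Weak points: A7 needs one of the two carboxyl groups of A8 to be acylated selectively onto an aryl metal, the alkoxide of A7 can undergo retro-aldol cleavage in competition with ring closure, and the reduction sequence creates a diol that must be differentiated.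
- Comparison: in reliability this road is better. The chosen plan offers instead the assembly of the fully substituted arene and the pyran in one step from simple alkynes, and it borrows the fluoride-displacement closure as the fallback for its key step.

Key step: step 9

Remark on the chemistry: C4 is carried as a mixture of both configurations from step 4 to step 13, because step 14 removes this centre; C2 is the only controlled stereocentre.

## Route

Step 1
Reactants: 1 (S)-2-methylglycidol, [(2S)-2-methyloxiran-2-yl]methanol
Product: 2 triisopropyl{[(2R)-2-methyloxiran-2-yl]methoxy}silane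
Conditions: TIPSCl, imidazole, DMF, 0 → 20 °C
Reagents that add atoms: chlorotriisopropylsilane, CC(C)[Si](Cl)(C(C)C)C(C)C
Why: Silyl ether formation at a primary alcohol; the hindered triisopropylsilyl group should not migrate to the tertiary alkoxide of step 6 and is removed by fluoride in step 10. The stereocentre is untouched; only its descriptor changes from S to R through the change in priorities.

Step 2
Reactants: 2 triisopropyl{[(2R)-2-methyloxiran-2-yl]methoxy}silane
Product: 3 (2R)-2-methyl-1-(triisopropylsilyloxy)pent-4-en-2-ol
Conditions: vinylmagnesium bromide, CuI (10 mol %), THF, −40 → 0 °C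
Reagents that add atoms: vinylmagnesium bromide, C=C[Mg]Br
Why: Copper-catalysed Grignard opening of a 2,2-disubstituted epoxide at its unsubstituted carbon (SN2); the bond from the quaternary carbon to oxygen is not broken, so the configuration of the tertiary carbinol is retained.

Step 3
Reactants: 3 (2R)-2-methyl-1-(triisopropylsilyloxy)pent-4-en-2-ol
Product: 4 (3R)-3-hydroxy-3-methyl-4-(triisopropylsilyloxy)butanal
Conditions: O3, CH2Cl2, −78 °C; then PPh3, −78 → 20 °C
Reagents that add atoms: ozone, [O-][O+]=O
Why: Ozonolysis with reductive work-up of a terminal alkene; the β-hydroxy aldehyde is used crude because it is prone to dehydration.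

Step 4
Reactants: 4 (3R)-3-hydroxy-3-methyl-4-(triisopropylsilyloxy)butanal; 5 ethynyl(trimethyl)silane
Product: 7 (3RS,5R)-5-methyl-1-(trimethylsilyl)-6-(triisopropylsilyloxy)hex-1-yne-3,5-diol, via lithium trimethylsilylacetylide 6 (not isolated)
Conditions: 5 (2.6 equiv), n-BuLi (2.5 equiv), THF, −78 °C; then 4, −78 °C; aq NH4Cl
Reagents that add atoms: none
Why: 1,2-Addition of a lithium acetylide to an aldehyde; at −78 °C addition should outrun retro-aldol cleavage of the β-alkoxide, and the excess acetylide covers the free hydroxyl. The new carbinol centre forms as a mixture, which does not matter because it is removed in step 14.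

Step 5
Reactants: 7 (3RS,5R)-5-methyl-1-(trimethylsilyl)-6-(triisopropylsilyloxy)hex-1-yne-3,5-diol
Product: 8 (2R,4RS)-4-methoxy-2-methyl-6-(trimethylsilyl)-1-(triisopropylsilyloxy)hex-5-yn-2-ol
Conditions: Me3OBF4 (1.3 equiv), 1,8-bis(dimethylamino)naphthalene (1.5 equiv), CH2Cl2, 0 → 20 °C
Reagents that add atoms: trimethyloxonium tetrafluoroborate, C[O+](C)C.F[B-](F)(F)F
Why: O-Alkylation with an oxonium salt under non-basic conditions; the secondary propargylic hydroxyl should react and the hindered tertiary one should not, and the alkynylsilane is never exposed to an alkoxide. The methyl ether is the masked form of the C3=C4 alkene.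

Step 6
Reactants: 8 (2R,4RS)-4-methoxy-2-methyl-6-(trimethylsilyl)-1-(triisopropylsilyloxy)hex-5-yn-2-ol; 9 trichloroethylene
Product: 11 {[(2R,4RS)-2-[(E)-1,2-dichloroethenyl]oxy-4-methoxy-2-methyl-6-(trimethylsilyl)hex-5-yn-1-yl]oxy}triisopropylsilane, via potassium alkoxide 10 (not isolated)
Conditions: KH (1.3 equiv), THF, 0 °C; then 9 (1.2 equiv), −50 → 20 °C
Reagents that add atoms: none
Why: The potassium alkoxide eliminates HCl from trichloroethylene and adds anti to the dichloroacetylene so formed, giving the (E)-1,2-dichlorovinyl ether (the trichloroethylene route to ynol ethers). The bond from C2 to oxygen is not involved, so C2 keeps its configuration.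

Step 7
Reactants: 11 {[(2R,4RS)-2-[(E)-1,2-dichloroethenyl]oxy-4-methoxy-2-methyl-6-(trimethylsilyl)hex-5-yn-1-yl]oxy}triisopropylsilane
Product: 14 diisopropyl(methoxy){[(2R,4RS)-4-methoxy-2-methyl-6-(trimethylsilyl)-1-(triisopropylsilyloxy)hex-5-yn-2-yl]oxyethynyl}silane, via lithium alkynyl ether 12 (not isolated), via chlorosilane 13 (not isolated)
Conditions: n-BuLi (2.3 equiv), THF, −78 → −40 °C; i-Pr2SiCl2 (3 equiv), −78 → 0 °C; then MeOH, Et3N, 0 °C
Reagents that add atoms: dichlorodiisopropylsilane, CC(C)[Si](Cl)(Cl)C(C)C; methanol, CO
Why: n-BuLi eliminates HCl and exchanges the remaining chlorine for lithium, and the lithium alkynyl ether is silylated once by the hindered dichlorosilane. Methanolysis of the remaining Si–Cl bond gives a methoxysilane that stays oxidisable and is bulky enough to outlast step 8.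

Step 8
Reactants: 14 diisopropyl(methoxy){[(2R,4RS)-4-methoxy-2-methyl-6-(trimethylsilyl)-1-(triisopropylsilyloxy)hex-5-yn-2-yl]oxyethynyl}silane
Product: 15 diisopropyl(methoxy){[(2R,4RS)-4-methoxy-2-methyl-1-(triisopropylsilyloxy)hex-5-yn-2-yl]oxyethynyl}silane
Conditions: K2CO3 (0.3 equiv), MeOH/THF, 0 °C
Reagents that add atoms: none
Why: Base-catalysed protiodesilylation of an alkynylsilane; methoxide should attack the unhindered trimethylsilyl group, while the diisopropylsilyl group is shielded and exchange of its methoxy group with the solvent changes nothing. The reaction is kept at 0 °C because the product is a thermally labile tert-alkyl ynol ether.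

Step 9
Reactants: 15 diisopropyl(methoxy){[(2R,4RS)-4-methoxy-2-methyl-1-(triisopropylsilyloxy)hex-5-yn-2-yl]oxyethynyl}silane; 16 but-3-yn-2-one
Product: 17 1-[(2R,4RS)-8-[diisopropyl(methoxy)silyl]-4-methoxy-2-methyl-2-(triisopropylsilyloxymethyl)-3,4-dihydro-2H-chromen-6-yl]ethanone
Conditions: Cp*RuCl(cod) (10 mol %), 16 (3 equiv), ClCH2CH2Cl, 20 °C, 15 added slowly
Reagents that add atoms: none
Why: Proposed new method: Cp*RuCl(cod) should bind both alkynes of 15 and couple them oxidatively to a ruthenacycle, which forms C4a–C8a and closes the dihydropyran ring (six-membered, from a 1,7-diyne that the quaternary C2 biases toward folding). Insertion of 16 and reductive elimination then form C5–C6 and C7–C8 and close the benzene ring, so two rings and three C–C bonds arise in one operation. The closest known reaction type is the Cp*RuCl-catalysed [2+2+2] cycloaddition of unsymmetrical 1,6- and 1,7-diynes with terminal alkynes, in which a substituent on one diyne terminus sends the alkyne substituent to the meta position; what is new is an O-tert-alkyl ynol ether as a diyne terminus. The step needs regioselectivity in the insertion of 16: the bulky silyl group on C8 should force the acetyl-bearing carbon onto the unhindered C5 terminus, giving the 6-acetyl isomer, and the excess of 16 should suppress dimerisation of the diyne. No stereocentre is formed; C2 is a spectator and C4 stays a mixture. The temperature is held at 20 °C because tert-alkyl ynol ethers fragment to ketenes on heating, and the saturated C3–C4 tether removes the [3,3] path that an allyl ynol ether would have.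

Step 10
Reactants: 17 1-[(2R,4RS)-8-[diisopropyl(methoxy)silyl]-4-methoxy-2-methyl-2-(triisopropylsilyloxymethyl)-3,4-dihydro-2H-chromen-6-yl]ethanone
Product: 19 1-[(2R,4RS)-8-hydroxy-2-(hydroxymethyl)-4-methoxy-2-methyl-3,4-dihydro-2H-chromen-6-yl]ethanone, via aryl fluorosilane 18 (not isolated)
Conditions: TBAF (5 equiv), THF, 20 °C; then KHCO3, 30% aq H2O2, MeOH, 45 °C
Reagents that add atoms: hydrogen peroxide, OO
Why: Tamao–Fleming oxidation of an arylsilane; fluoride replaces methoxide on silicon and cleaves the silyl ether, and hydroperoxide then induces migration of the aryl group from silicon to oxygen at the same ring carbon. The acetyl group is meta to the new phenol, so no Dakin-type oxidation is expected.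

Step 11
Reactants: 19 1-[(2R,4RS)-8-hydroxy-2-(hydroxymethyl)-4-methoxy-2-methyl-3,4-dihydro-2H-chromen-6-yl]ethanone
Product: 20 1-[(2R,4RS)-2-(hydroxymethyl)-4,8-dimethoxy-2-methyl-3,4-dihydro-2H-chromen-6-yl]ethanone
Conditions: MeI (1.5 equiv), K2CO3, DMF, 20 °C
Reagents that add atoms: iodomethane, CI
Why: Williamson ether synthesis; K2CO3 deprotonates only the phenol, so the primary alcohol stays free.

Step 12
Reactants: 21 ferulic acid, (E)-3-(4-hydroxy-3-methoxyphenyl)prop-2-enoic acid
Product: 22 (E)-3-(4-acetoxy-3-methoxyphenyl)prop-2-enoic acid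
Conditions: NaOH (aq), Ac2O, 0 °C; then HCl to pH 2
Reagents that add atoms: acetic anhydride, CC(=O)OC(C)=O
Why: Schotten–Baumann acetylation of the phenoxide in water, where the carboxylate does not keep an acyl group. The acetate prevents the phenol from being acylated in step 13.

Step 13
Reactants: 20 1-[(2R,4RS)-2-(hydroxymethyl)-4,8-dimethoxy-2-methyl-3,4-dihydro-2H-chromen-6-yl]ethanone; 22 (E)-3-(4-acetoxy-3-methoxyphenyl)prop-2-enoic acid
Product: 23 [(2R,4RS)-6-acetyl-4,8-dimethoxy-2-methyl-3,4-dihydro-2H-chromen-2-yl]methyl (E)-3-(4-acetoxy-3-methoxyphenyl)prop-2-enoate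
Conditions: EDC·HCl (1.5 equiv), DMAP (0.2 equiv), CH2Cl2, 0 → 20 °C
Reagents that add atoms: none
Why: Steglich esterification; the bond is made at the acyl carbon because substitution at the neopentyl-type CH2 group would be slow.

Step 14
Reactants: 23 [(2R,4RS)-6-acetyl-4,8-dimethoxy-2-methyl-3,4-dihydro-2H-chromen-2-yl]methyl (E)-3-(4-acetoxy-3-methoxyphenyl)prop-2-enoate
Product: 24 [(2R)-6-acetyl-8-methoxy-2-methyl-2H-chromen-2-yl]methyl (E)-3-(4-acetoxy-3-methoxyphenyl)prop-2-enoate
Conditions: TsOH·H2O (10 mol %), 5 Å molecular sieves, toluene, 80 °C, dark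
Reagents that add atoms: none
Why: Acid-catalysed E1 elimination of methanol from a 4-alkoxychroman; ionisation at C4 is assisted by O1 through the ring, and loss of a proton from C3 (C2 has none) can give only the conjugated 2H-chromene. Both C4 epimers converge, the acylated primary oxygen cannot trap the cation, and the sieves take up methanol.

Step 15
Reactants: 24 [(2R)-6-acetyl-8-methoxy-2-methyl-2H-chromen-2-yl]methyl (E)-3-(4-acetoxy-3-methoxyphenyl)prop-2-enoate
Product: 25 [(2R)-6-acetyl-8-methoxy-2-methyl-2H-chromen-2-yl]methyl (E)-3-(4-hydroxy-3-methoxyphenyl)prop-2-enoate (CNP0168033.1)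
Conditions: pyrrolidine (3 equiv), CH2Cl2, 0 °C
Reagents that add atoms: none
Why: Aminolysis of an aryl acetate by a secondary amine; the alkyl cinnamate and the ketone should not react at 0 °C.

## Compound list

1 | (S)-2-methylglycidol, [(2S)-2-methyloxiran-2-yl]methanol | OC[C@@]1(C)CO1 | starting material
2 | triisopropyl{[(2R)-2-methyloxiran-2-yl]methoxy}silane | CC(C)[Si](C(C)C)(C(C)C)OC[C@@]1(C)CO1 | intermediate
3 | (2R)-2-methyl-1-(triisopropylsilyloxy)pent-4-en-2-ol | CC(C)[Si](C(C)C)(C(C)C)OC[C@@](O)(C)CC=C | intermediate
4 | (3R)-3-hydroxy-3-methyl-4-(triisopropylsilyloxy)butanal | CC(C)[Si](C(C)C)(C(C)C)OC[C@@](O)(C)CC=O | intermediate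
5 | ethynyl(trimethyl)silane (trimethylsilylacetylene) | C#C[Si](C)(C)C | starting material
6 | lithium trimethylsilylacetylide | [Li]C#C[Si](C)(C)C | intermediate
7 | (3RS,5R)-5-methyl-1-(trimethylsilyl)-6-(triisopropylsilyloxy)hex-1-yne-3,5-diol | CC(C)[Si](C(C)C)(C(C)C)OC[C@@](O)(C)CC(O)C#C[Si](C)(C)C | intermediate
8 | (2R,4RS)-4-methoxy-2-methyl-6-(trimethylsilyl)-1-(triisopropylsilyloxy)hex-5-yn-2-ol | CC(C)[Si](C(C)C)(C(C)C)OC[C@@](O)(C)CC(OC)C#C[Si](C)(C)C | intermediate
9 | trichloroethylene | ClC=C(Cl)Cl | starting material
10 | potassium (2R,4RS)-4-methoxy-2-methyl-6-(trimethylsilyl)-1-(triisopropylsilyloxy)hex-5-yn-2-olate | CC(C)[Si](C(C)C)(C(C)C)OC[C@@]([O-])(C)CC(OC)C#C[Si](C)(C)C.[K+] | intermediate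
11 | {[(2R,4RS)-2-[(E)-1,2-dichloroethenyl]oxy-4-methoxy-2-methyl-6-(trimethylsilyl)hex-5-yn-1-yl]oxy}triisopropylsilane | CC(C)[Si](C(C)C)(C(C)C)OC[C@@](O/C(Cl)=C\Cl)(C)CC(OC)C#C[Si](C)(C)C | intermediate
12 | lithium 2-{[(2R,4RS)-4-methoxy-2-methyl-6-(trimethylsilyl)-1-(triisopropylsilyloxy)hex-5-yn-2-yl]oxy}ethynide | CC(C)[Si](C(C)C)(C(C)C)OC[C@@](OC#C[Li])(C)CC(OC)C#C[Si](C)(C)C | intermediate
13 | chlorodiisopropyl{[(2R,4RS)-4-methoxy-2-methyl-6-(trimethylsilyl)-1-(triisopropylsilyloxy)hex-5-yn-2-yl]oxyethynyl}silane | CC(C)[Si](C(C)C)(C(C)C)OC[C@@](OC#C[Si](Cl)(C(C)C)C(C)C)(C)CC(OC)C#C[Si](C)(C)C | intermediate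
14 | diisopropyl(methoxy){[(2R,4RS)-4-methoxy-2-methyl-6-(trimethylsilyl)-1-(triisopropylsilyloxy)hex-5-yn-2-yl]oxyethynyl}silane | CC(C)[Si](C(C)C)(C(C)C)OC[C@@](OC#C[Si](OC)(C(C)C)C(C)C)(C)CC(OC)C#C[Si](C)(C)C | intermediate
15 | diisopropyl(methoxy){[(2R,4RS)-4-methoxy-2-methyl-1-(triisopropylsilyloxy)hex-5-yn-2-yl]oxyethynyl}silane | CC(C)[Si](C(C)C)(C(C)C)OC[C@@](OC#C[Si](OC)(C(C)C)C(C)C)(C)CC(OC)C#C | intermediate
16 | but-3-yn-2-one | CC(=O)C#C | starting material
17 | 1-[(2R,4RS)-8-[diisopropyl(methoxy)silyl]-4-methoxy-2-methyl-2-(triisopropylsilyloxymethyl)-3,4-dihydro-2H-chromen-6-yl]ethanone | CC(C)[Si](C(C)C)(C(C)C)OC[C@@]1(C)CC(OC)c2cc(C(C)=O)cc([Si](OC)(C(C)C)C(C)C)c2O1 | intermediate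
18 | 1-[(2R,4RS)-8-[fluoro(diisopropyl)silyl]-2-(hydroxymethyl)-4-methoxy-2-methyl-3,4-dihydro-2H-chromen-6-yl]ethanone | OC[C@@]1(C)CC(OC)c2cc(C(C)=O)cc([Si](F)(C(C)C)C(C)C)c2O1 | intermediate
19 | 1-[(2R,4RS)-8-hydroxy-2-(hydroxymethyl)-4-methoxy-2-methyl-3,4-dihydro-2H-chromen-6-yl]ethanone | OC[C@@]1(C)CC(OC)c2cc(C(C)=O)cc(O)c2O1 | intermediate
20 | 1-[(2R,4RS)-2-(hydroxymethyl)-4,8-dimethoxy-2-methyl-3,4-dihydro-2H-chromen-6-yl]ethanone | OC[C@@]1(C)CC(OC)c2cc(C(C)=O)cc(OC)c2O1 | intermediate
21 | ferulic acid, (E)-3-(4-hydroxy-3-methoxyphenyl)prop-2-enoic acid | COc1cc(/C=C/C(=O)O)ccc1O | starting material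
22 | (E)-3-(4-acetoxy-3-methoxyphenyl)prop-2-enoic acid | COc1cc(/C=C/C(=O)O)ccc1OC(C)=O | intermediate
23 | [(2R,4RS)-6-acetyl-4,8-dimethoxy-2-methyl-3,4-dihydro-2H-chromen-2-yl]methyl (E)-3-(4-acetoxy-3-methoxyphenyl)prop-2-enoate | COc1cc(/C=C/C(=O)OC[C@@]2(C)CC(OC)c3cc(C(C)=O)cc(OC)c3O2)ccc1OC(C)=O | intermediate
24 | [(2R)-6-acetyl-8-methoxy-2-methyl-2H-chromen-2-yl]methyl (E)-3-(4-acetoxy-3-methoxyphenyl)prop-2-enoate | COc1cc(/C=C/C(=O)OC[C@@]2(C)C=Cc3cc(C(C)=O)cc(OC)c3O2)ccc1OC(C)=O | intermediate
25 | [(2R)-6-acetyl-8-methoxy-2-methyl-2H-chromen-2-yl]methyl (E)-3-(4-hydroxy-3-methoxyphenyl)prop-2-enoate | COc1cc(/C=C/C(=O)OC[C@@]2(C)C=Cc3cc(C(C)=O)cc(OC)c3O2)ccc1O | target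

## Step count and least certain steps

Total: 15 steps. Longest linear sequence: 14 steps (steps 1–11 and 13–15, from 1 to 25); step 12 is a one-step side branch.

**Step 9 (key step).** The most likely failure is decomposition of the ynol ether at the metal (hydration, fragmentation to a ketene, oligomerisation) faster than oxidative coupling, because an electron-rich, hindered ynol ether alkyne is an untested partner for ruthenacycle formation. Incomplete regiocontrol in the insertion of 16 is the second risk.

The fallback forms the O1–C8a bond by a known fluoride displacement instead of the cycloaddition. It sets out from aldehyde 4 and returns at alcohol 20.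
- Commercial 1-(4-fluoro-3-methoxyphenyl)ethanone F1 is converted into its ketal 2-(4-fluoro-3-methoxyphenyl)-2-methyl-1,3-dioxolane F2 (ethylene glycol, TsOH, toluene, water removal).
- Lithiation next to fluorine (s-BuLi, PMDTA, THF, −78 °C) and addition of the aryllithium to 4 should give (1RS,3R)-1-[2-fluoro-3-methoxy-5-(2-methyl-1,3-dioxolan-2-yl)phenyl]-3-methyl-4-(triisopropylsilyloxy)butane-1,3-diol F3.
- Methylation of the benzylic hydroxyl as in step 5 gives the methyl ether (2R,4RS)-4-[2-fluoro-3-methoxy-5-(2-methyl-1,3-dioxolan-2-yl)phenyl]-4-methoxy-2-methyl-1-(triisopropylsilyloxy)butan-2-ol F4.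
- Mild aqueous acid (PPTS, acetone/water) frees the ketone 1-{4-fluoro-3-[(1RS,3R)-3-hydroxy-1-methoxy-3-methyl-4-(triisopropylsilyloxy)butyl]-5-methoxyphenyl}ethanone F5, in which fluorine is para to the acetyl group.
- NaH in DMF should then let the tertiary alkoxide displace fluoride (nucleophilic aromatic substitution, six-membered ring, C2–O bond untouched), giving 1-[(2R,4RS)-4,8-dimethoxy-2-methyl-2-(triisopropylsilyloxymethyl)-3,4-dihydro-2H-chromen-6-yl]ethanone F6. TBAF then gives 20.

**Step 8.** The most likely failure is competing cleavage of the ynol ether C–Si bond by methoxide, because an alkoxy-substituted acetylide is a good leaving group and the steric margin may not be enough.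

The fallback reverses the order of unmasking and ring formation. It sets out from 14 and returns at 19.
- 14 is cyclised with 16 with the trimethylsilyl group still in place, under a catalyst that accepts two substituted diyne termini (for example [Rh(cod)2]BF4 with BINAP, CH2Cl2, 20 °C). The acetyl-bearing carbon should still bond to C5, the terminus with the smaller silyl group. This gives 1-[(2R,4RS)-8-[diisopropyl(methoxy)silyl]-4-methoxy-2-methyl-2-(triisopropylsilyloxymethyl)-5-(trimethylsilyl)-3,4-dihydro-2H-chromen-6-yl]ethanone F9.
- In the fluoride stage of step 10 (TBAF, wet THF, 45 °C) the crowded aryl–SiMe3 bond next to the acetyl group should undergo protodesilylation while the C8 silicon is oxidised, which leads to 19.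

**Step 6.** The most likely failure is transfer of the alkynyl trimethylsilyl group to the hindered potassium alkoxide, or sluggish addition of the tertiary alkoxide to dichloroacetylene.

The fallback builds the ynol ether carbons from a formate. It sets out from 8 and returns at 14.
- Formylation (acetic formic anhydride, pyridine) gives (2R,4RS)-4-methoxy-2-methyl-6-(trimethylsilyl)-1-(triisopropylsilyloxy)hex-5-yn-2-yl formate F7.
- Dibromo-olefination of the formate carbonyl (CBr4, PPh3, CH2Cl2) gives {[(2R,4RS)-2-(2,2-dibromoethenyl)oxy-4-methoxy-2-methyl-6-(trimethylsilyl)hex-5-yn-1-yl]oxy}triisopropylsilane F8.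
- n-BuLi (2.2 equiv, THF, −78 °C) converts F8 by elimination and bromine–lithium exchange into the same lithium alkynyl ether 12, which is silylated and methanolysed as in step 7 to give 14.

**Step 10.** The most likely failure is protodesilylation of the aryl–silicon bond by fluoride in place of oxidation, because the hindered diisopropylsilyl group accepts hydroperoxide slowly.

The fallback uses silicon as a placeholder for iodine instead of oxygen. It sets out from 17 and returns at 20.
- ICl (CH2Cl2, 0 °C) should replace the silyl group at its ipso carbon, giving 1-[(2R,4RS)-8-iodo-4-methoxy-2-methyl-2-(triisopropylsilyloxymethyl)-3,4-dihydro-2H-chromen-6-yl]ethanone F10.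
- Copper-catalysed coupling with methanol (CuI, 1,10-phenanthroline, Cs2CO3, MeOH/toluene, 100 °C) gives the methyl ether F6 described above, and TBAF gives 20.

**Step 14.** The most likely failure is slow ionisation at C4, because the acetyl group para to O1 weakens the donation from O1. Prolonged heating with acid could then ionise the C2–O1 bond, with loss of configurational purity, or cleave the aryl acetate.

The fallback replaces the E1 process by substitution followed by base-induced elimination. It sets out from 23 and returns at 24.
- Acetyl bromide with a catalytic amount of ZnBr2 (CH2Cl2, 0 °C) should convert the benzylic methyl ether into [(2R,4RS)-6-acetyl-4-bromo-8-methoxy-2-methyl-3,4-dihydro-2H-chromen-2-yl]methyl (E)-3-(4-acetoxy-3-methoxyphenyl)prop-2-enoate F11.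
- DBU (toluene, 20 °C) removes HBr toward C3, the only β-position with hydrogen, giving 24.

## Further compounds

F1 | step 9 | 1-(4-fluoro-3-methoxyphenyl)ethanone | COc1cc(C(C)=O)ccc1F
F2 | step 9 | 2-(4-fluoro-3-methoxyphenyl)-2-methyl-1,3-dioxolane | COc1cc(C2(C)OCCO2)ccc1F
F3 | step 9 | (1RS,3R)-1-[2-fluoro-3-methoxy-5-(2-methyl-1,3-dioxolan-2-yl)phenyl]-3-methyl-4-(triisopropylsilyloxy)butane-1,3-diol | CC(C)[Si](C(C)C)(C(C)C)OC[C@@](O)(C)CC(O)c1cc(C2(C)OCCO2)cc(OC)c1F
F4 | step 9 | (2R,4RS)-4-[2-fluoro-3-methoxy-5-(2-methyl-1,3-dioxolan-2-yl)phenyl]-4-methoxy-2-methyl-1-(triisopropylsilyloxy)butan-2-ol | CC(C)[Si](C(C)C)(C(C)C)OC[C@@](O)(C)CC(OC)c1cc(C2(C)OCCO2)cc(OC)c1F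
F5 | step 9 | 1-{4-fluoro-3-[(1RS,3R)-3-hydroxy-1-methoxy-3-methyl-4-(triisopropylsilyloxy)butyl]-5-methoxyphenyl}ethanone | CC(C)[Si](C(C)C)(C(C)C)OC[C@@](O)(C)CC(OC)c1cc(C(C)=O)cc(OC)c1F
F6 | step 9 | 1-[(2R,4RS)-4,8-dimethoxy-2-methyl-2-(triisopropylsilyloxymethyl)-3,4-dihydro-2H-chromen-6-yl]ethanone | CC(C)[Si](C(C)C)(C(C)C)OC[C@@]1(C)CC(OC)c2cc(C(C)=O)cc(OC)c2O1
F7 | step 6 | (2R,4RS)-4-methoxy-2-methyl-6-(trimethylsilyl)-1-(triisopropylsilyloxy)hex-5-yn-2-yl formate | CC(C)[Si](C(C)C)(C(C)C)OC[C@@](OC=O)(C)CC(OC)C#C[Si](C)(C)C
F8 | step 6 | {[(2R,4RS)-2-(2,2-dibromoethenyl)oxy-4-methoxy-2-methyl-6-(trimethylsilyl)hex-5-yn-1-yl]oxy}triisopropylsilane | CC(C)[Si](C(C)C)(C(C)C)OC[C@@](OC=C(Br)Br)(C)CC(OC)C#C[Si](C)(C)C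
F9 | step 8 | 1-[(2R,4RS)-8-[diisopropyl(methoxy)silyl]-4-methoxy-2-methyl-2-(triisopropylsilyloxymethyl)-5-(trimethylsilyl)-3,4-dihydro-2H-chromen-6-yl]ethanone | CC(C)[Si](C(C)C)(C(C)C)OC[C@@]1(C)CC(OC)c2c([Si](C)(C)C)c(C(C)=O)cc([Si](OC)(C(C)C)C(C)C)c2O1
F10 | step 10 | 1-[(2R,4RS)-8-iodo-4-methoxy-2-methyl-2-(triisopropylsilyloxymethyl)-3,4-dihydro-2H-chromen-6-yl]ethanone | CC(C)[Si](C(C)C)(C(C)C)OC[C@@]1(C)CC(OC)c2cc(C(C)=O)cc(I)c2O1
F11 | step 14 | [(2R,4RS)-6-acetyl-4-bromo-8-methoxy-2-methyl-3,4-dihydro-2H-chromen-2-yl]methyl (E)-3-(4-acetoxy-3-methoxyphenyl)prop-2-enoate | COc1cc(/C=C/C(=O)OC[C@@]2(C)CC(Br)c3cc(C(C)=O)cc(OC)c3O2)ccc1OC(C)=O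
A1 | alternative 1 | trans-fused 2,2-diethyl-1,2-oxasilolane on C2–C3 of 8-methoxy-2-methyl-6-(2-methyl-1,3-dioxolan-2-yl)chromane | C1[C@@]2(C)[C@H](O[Si]1(CC)CC)Cc3cc(C4(C)OCCO4)cc(OC)c3O2
A2 | alternative 1 | (3R)-3-(diethylsilyloxy)-8-methoxy-2,2-dimethyl-6-(2-methyl-1,3-dioxolan-2-yl)chromane | CC[SiH](CC)O[C@@H]1Cc2cc(C3(C)OCCO3)cc(OC)c2OC1(C)C
A3 | alternative 2 | (R)-6-acetyl-2-(tert-butyldimethylsilyloxymethyl)-8-methoxy-2-methyl-2H-chromene-3-carbaldehyde | CC(C)(C)[Si](C)(C)OC[C@@]1(C)C(C=O)=Cc2cc(C(C)=O)cc(OC)c2O1
A4 | alternative 2 | 5-acetyl-2-hydroxy-3-methoxybenzaldehyde | COc1cc(C(C)=O)cc(C=O)c1O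
A5 | alternative 2 | (E)-4-(tert-butyldimethylsilyloxy)-3-methylbut-2-enal | CC(C)(C)[Si](C)(C)OC/C(C)=C/C=O
A6 | alternative 3 | methyl (R)-8-methoxy-2-methyl-6-(2-methyl-1,3-dioxolan-2-yl)-4-oxochromane-2-carboxylate | COC(=O)[C@@]1(C)CC(=O)c2cc(C3(C)OCCO3)cc(OC)c2O1
A7 | alternative 3 | methyl (R)-4-[2-fluoro-3-methoxy-5-(2-methyl-1,3-dioxolan-2-yl)phenyl]-2-hydroxy-2-methyl-4-oxobutanoate | COC(=O)[C@@](O)(C)CC(=O)c1cc(C2(C)OCCO2)cc(OC)c1F
A8 | alternative 3 | (R)-citramalic acid | OC(=O)[C@@](O)(C)CC(=O)O
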